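The route rests on disconnecting the C7'–O bond: the carbinol oxygen reaches the benzylic C7'–H of an arctigenin-type lactone through a temporary carboxyl on C8. The key step exploits that C7'–H is benzylic to the electron-rich veratryl ring and that C7' lies cis to the C8 carboxyl on lactone ring A: anodic oxidation gives the C7' cation, the carboxyl traps it, and in one operation lactone ring B of a cis-fused dilactone closes and C7' is set with the aryl group exo. The precursor is the (R)-β-veratrylmethyl butyrolactone bearing on C8 a free carboxyl cis to C7' and, trans, the guaiacylmethyl group as its pivalate. Saponification, relactonisation onto O9' and decarboxylation finish.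

Key step: step 10

Remark: lignan numbering is used (C9 lactone carbonyl, C8 its α-carbon, C7 the benzylic CH2 on C8, C8' the β-carbon, C9' the ring CH2, C7' the carbinol carbon, C10 the relay carboxyl carbon; ring A is the C9/C9' lactone, ring B the lactone closed in step 10); the target is (7'S,8R,8'R); the sense of induction in step 2 is assigned by analogy with enamide hydrogenation and is checked through the sign of rotation of the known lactone 6, the antipodal ligand being used otherwise.

Step 1
Reactants: 1 veratraldehyde; 2 dimethyl succinate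
Product: 3 (E)-4-(3,4-dimethoxyphenyl)-3-(methoxycarbonyl)but-3-enoic acid
Conditions: NaOMe, MeOH, reflux; then aq. HCl
Reagents that add atoms: none
Why: Stobbe condensation: the succinate enolate adds to the aldehyde, the alkoxide lactonises onto the distal ester, and base-induced opening of the paraconate gives the E-arylidene half-ester with the conjugated ester kept and the CH2CO2H arm free.

Step 2
Reactants: 3 (E)-4-(3,4-dimethoxyphenyl)-3-(methoxycarbonyl)but-3-enoic acid
Product: 4 (R)-4-(3,4-dimethoxyphenyl)-3-(methoxycarbonyl)butanoic acid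
Conditions: H2 (5 bar), [Rh(cod)((S,S)-Et-DuPhos)]BF4 (1 mol%), NaOMe (10 mol%), MeOH, rt
Reagents that add atoms: none
Why: Rhodium–bisphosphine asymmetric hydrogenation of an itaconate-type half-ester: chelation of the alkene and the β-carboxylate to the cationic rhodium centre fixes the enantioface that takes up H2 and sets C8' as R.

Step 3
Reactants: 4 (R)-4-(3,4-dimethoxyphenyl)-3-(methoxycarbonyl)butanoic acid
Product: 6 (R)-4-(3,4-dimethoxybenzyl)dihydrofuran-2(3H)-one, via potassium hydroxy carboxylate 5 (not isolated)
Conditions: KOH (1 equiv), EtOH; CaCl2, NaBH4, −10 °C → rt (Ca(BH4)2 formed in the flask); then 2 M HCl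
Reagents that add atoms: none
Why: Chemoselective borohydride reduction and lactonisation: Ca(BH4)2 reduces the methyl ester but not the carboxylate, and acid closes the γ-lactone from the CH2CO2H arm, so C8' stays R and the carbonyl ends up at C9.

Step 4
Reactants: 6 (R)-4-(3,4-dimethoxybenzyl)dihydrofuran-2(3H)-one
Product: 7 benzyl (4R)-4-(3,4-dimethoxybenzyl)-2-oxotetrahydrofuran-3-carboxylate (both C8 epimers, configurationally labile)
Conditions: LiN(SiMe3)2 (2.2 equiv), THF, −78 °C; BnOCOCl, −78 → −40 °C; aq. NH4Cl
Reagents that add atoms: benzyl chloroformate, O=C(Cl)OCc1ccccc1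
Why: Claisen-type C-acylation of the lactone lithium enolate with a chloroformate, the second equivalent of base storing the more acidic product as its enolate; the C8 configuration is irrelevant because C8 is deprotonated again in step 8.

Step 5
Reactants: 8 vanillin
Product: 9 4-formyl-2-methoxyphenyl pivalate
Conditions: t-BuCOCl, Et3N, DMAP (cat.), CH2Cl2, 0 °C → rt
Reagents that add atoms: pivaloyl chloride, CC(C)(C)C(=O)Cl
Why: Acylation of the phenol with an acid chloride under nucleophilic catalysis; the pivalate is bulky enough to survive the enolate alkylation and electron-poor enough to raise the oxidation potential of this ring for step 10.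

Step 6
Reactants: 9 4-formyl-2-methoxyphenyl pivalate
Product: 10 4-(hydroxymethyl)-2-methoxyphenyl pivalate
Conditions: NaBH4, MeOH/THF, 0 °C
Reagents that add atoms: none
Why: Borohydride reduction of the aldehyde, which leaves the hindered aryl ester untouched at 0 °C.

Step 7
Reactants: 10 4-(hydroxymethyl)-2-methoxyphenyl pivalate
Product: 11 4-(bromomethyl)-2-methoxyphenyl pivalate
Conditions: PBr3 (0.4 equiv), CH2Cl2, 0 °C
Reagents that add atoms: phosphorus tribromide, BrP(Br)Br
Why: Conversion of the benzylic alcohol into the bromide by SN2 displacement of its phosphite ester.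

Step 8
Reactants: 7 benzyl (4R)-4-(3,4-dimethoxybenzyl)-2-oxotetrahydrofuran-3-carboxylate; 11 4-(bromomethyl)-2-methoxyphenyl pivalate
Product: 12 benzyl 4-(3,4-dimethoxybenzyl)-3-[3-methoxy-4-(pivaloyloxy)benzyl]-2-oxotetrahydrofuran-3-carboxylate (C8' R; on C8 the new benzyl group trans and the ester cis to the C8' veratrylmethyl group)
Conditions: K2CO3, DMF, rt
Reagents that add atoms: none
Why: Malonate-type SN2 C-alkylation of the stabilised enolate, in which the benzylic bromide approaches the planar C8 anti to the C8' veratrylmethyl group, so the quaternary C8 is formed with the new benzyl group trans and the ester cis to C7'.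

Step 9
Reactants: 12 benzyl ester of the quaternary lactone
Product: 13 4-(3,4-dimethoxybenzyl)-3-[3-methoxy-4-(pivaloyloxy)benzyl]-2-oxotetrahydrofuran-3-carboxylic acid (configuration as in 12; carboxyl cis to C7')
Conditions: H2 (1 atm), 10% Pd/C, EtOAc, rt
Reagents that add atoms: none
Why: Hydrogenolysis of the benzyl ester over palladium under neutral conditions, which frees the relay carboxyl without touching the lactone, the pivalate or C8 and leaves no amine or soluble metal to interfere at the anode.

Step 10
Reactants: 13 relay acid (carboxyl on C8 cis to C7')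
Product: 14 1-[3-methoxy-4-(pivaloyloxy)benzyl]-6-exo-(3,4-dimethoxyphenyl)-3,7-dioxabicyclo[3.3.0]octane-2,8-dione (cis-fused, C7' S)
Conditions: undivided cell, graphite anode, Pt cathode, constant current (about 2.2 F/mol), n-Bu4NBF4, 2,4,6-collidine (1 equiv), MeCN/HFIP 4:1, rt
Reagents that add atoms: none
Why: Electron transfer from the veratryl ring (the most easily oxidised π-system) at the carbon anode, loss of the C7' proton to collidine and a second electron transfer give a para-methoxy-stabilised benzylic cation at C7', which the carboxyl on C8 captures with loss of a proton while protons are reduced to H2 at the cathode. The closest known reaction type is the oxidative (anodic or quinone-mediated) benzylic C–H lactonisation of 4-arylbutanoic acids that carry electron-rich arenes. Ring B (C8, C10, O, C7', C8') closes by 5-exo-trig attack of the carboxyl oxygen on the cationic C7'. The new stereocentre C7' is controlled by the cis ring fusion of the bicyclo[3.3.0] dilactone: of the two rotamers of the cation that the cis carboxyl can reach, the one that places the aryl group on the convex (exo) face, away from the C9' methylene of ring A, is favoured, which gives 7'S. Site selectivity for C7' over C7 is needed and is secured by the lower oxidation potential of the dimethoxy ring compared with the acyloxy-methoxy ring, by the electron-poor quaternary C8 next to C7, and by the fact that only a C7' cation has a five-membered trap; weak base, HFIP and a limited charge keep the acid from anodic decarboxylation and the product from further oxidation.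

Step 11
Reactants: 14 dilactone
Product: 16 4-[(S)-(3,4-dimethoxyphenyl)(hydroxy)methyl]-3-(4-hydroxy-3-methoxybenzyl)-2-oxotetrahydrofuran-3-carboxylic acid (C8' R; both C8 epimers), via trilithium salt 15 (not isolated)
Conditions: LiOH (8 equiv), THF/H2O, rt; then 1 M HCl to pH 3, 0 °C, EtOAc (crude acid used at once)
Reagents that add atoms: lithium hydroxide, [Li+].[OH-]
Why: Hydroxide saponification (acyl–oxygen cleavage, so C7' keeps its configuration) opens both lactones and the pivalate, and on acidification the unhindered primary O9'–H closes the γ-lactone first (5-exo-trig at a gem-dicarboxylic acid), the hindered benzylic hydroxyl lagging behind.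

Step 12
Reactants: 16 lactone acid (C8 epimers)
Product: 18 4-[(S)-(tert-butyldimethylsilyloxy)(3,4-dimethoxyphenyl)methyl]-3-[4-(tert-butyldimethylsilyloxy)-3-methoxybenzyl]-2-oxotetrahydrofuran-3-carboxylic acid (C8 epimers), via tris-silyl derivative 17 (not isolated)
Conditions: t-BuMe2SiOTf (3.5 equiv), 2,6-lutidine, CH2Cl2, −40 → 0 °C; then THF/H2O/AcOH, rt
Reagents that add atoms: tert-butyldimethylsilyl triflate, CC(C)(C)[Si](C)(C)OS(=O)(=O)C(F)(F)F
Why: Silylation of the hydroxyl, phenol and carboxyl groups with a silyl triflate and a hindered pyridine, followed by selective hydrolysis of the labile silyl ester; capping O7' rules out re-closure to 14 on heating and acyl migration during the later equilibration.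

Step 13
Reactants: 18 bis-silyl lactone acid (C8 epimers)
Product: 20 bis(tert-butyldimethylsilyl) ether of the target (8,8'-trans; C8 R, C8' R, C7' S), via C8-epimeric lactone 19 (not isolated)
Conditions: toluene, 110 °C; then DBU (0.5 equiv), 110 °C
Reagents that add atoms: none
Why: Thermal decarboxylation of the malonic half-ester-type acid through a six-membered transition state gives the lactone enol, and amidine-mediated enolisation then equilibrates C8 to the thermodynamically preferred 8,8'-trans lactone with the benzyl group anti to the bulky silyloxybenzyl substituent.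

Step 14
Reactants: 20 bis-silyl ether of the target
Product: 21 (3R,4R)-4-[(S)-(3,4-dimethoxyphenyl)(hydroxy)methyl]-3-(4-hydroxy-3-methoxybenzyl)dihydrofuran-2(3H)-one
Conditions: Bu4NF (3 equiv), AcOH (3 equiv), THF, 0 °C → rt
Reagents that add atoms: none
Why: Fluoride-mediated cleavage of both silyl ethers, buffered with acetic acid so that neither C8 nor the lactone is disturbed.

Compound list

1 | veratraldehyde (3,4-dimethoxybenzaldehyde) | COc1ccc(C=O)cc1OC | starting material
2 | dimethyl succinate | COC(=O)CCC(=O)OC | starting material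
3 | (E)-4-(3,4-dimethoxyphenyl)-3-(methoxycarbonyl)but-3-enoic acid | COC(=O)/C(CC(=O)O)=C/c1ccc(OC)c(OC)c1 | intermediate
4 | (R)-4-(3,4-dimethoxyphenyl)-3-(methoxycarbonyl)butanoic acid | COC(=O)[C@@H](CC(=O)O)Cc1ccc(OC)c(OC)c1 | intermediate
5 | potassium (R)-4-(3,4-dimethoxyphenyl)-3-(hydroxymethyl)butanoate | [K+].[O-]C(=O)C[C@H](CO)Cc1ccc(OC)c(OC)c1 | intermediate (not isolated)
6 | (R)-4-(3,4-dimethoxybenzyl)dihydrofuran-2(3H)-one | O=C1OC[C@H](Cc2ccc(OC)c(OC)c2)C1 | intermediate
7 | benzyl (4R)-4-(3,4-dimethoxybenzyl)-2-oxotetrahydrofuran-3-carboxylate, C8 epimers | O=C1OC[C@H](Cc2ccc(OC)c(OC)c2)C1C(=O)OCc1ccccc1 | intermediate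
8 | vanillin | COc1cc(C=O)ccc1O | starting material
9 | 4-formyl-2-methoxyphenyl pivalate | COc1cc(C=O)ccc1OC(=O)C(C)(C)C | intermediate
10 | 4-(hydroxymethyl)-2-methoxyphenyl pivalate | COc1cc(CO)ccc1OC(=O)C(C)(C)C | intermediate
11 | 4-(bromomethyl)-2-methoxyphenyl pivalate | COc1cc(CBr)ccc1OC(=O)C(C)(C)C | intermediate
12 | benzyl 4-(3,4-dimethoxybenzyl)-3-[3-methoxy-4-(pivaloyloxy)benzyl]-2-oxotetrahydrofuran-3-carboxylate, benzyl groups trans, ester cis to C7' | COc1cc(C[C@@]2(C(=O)OCc3ccccc3)C(=O)OC[C@@H]2Cc2ccc(OC)c(OC)c2)ccc1OC(=O)C(C)(C)C | intermediate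
13 | 4-(3,4-dimethoxybenzyl)-3-[3-methoxy-4-(pivaloyloxy)benzyl]-2-oxotetrahydrofuran-3-carboxylic acid, benzyl groups trans, carboxyl cis to C7' | COc1cc(C[C@@]2(C(=O)O)C(=O)OC[C@@H]2Cc2ccc(OC)c(OC)c2)ccc1OC(=O)C(C)(C)C | intermediate (key-step precursor)
14 | 1-[3-methoxy-4-(pivaloyloxy)benzyl]-6-exo-(3,4-dimethoxyphenyl)-3,7-dioxabicyclo[3.3.0]octane-2,8-dione | COc1cc(C[C@@]23C(=O)OC[C@@H]2[C@H](OC3=O)c2ccc(OC)c(OC)c2)ccc1OC(=O)C(C)(C)C | intermediate (key-step product)
15 | trilithium salt (dicarboxylate, phenoxide) of 2-[(1S,2R)-1-(3,4-dimethoxyphenyl)-1,3-dihydroxypropan-2-yl]-2-(4-hydroxy-3-methoxybenzyl)malonic acid | [Li+].[Li+].[Li+].COc1cc(CC(C(=O)[O-])(C(=O)[O-])[C@H](CO)[C@H](O)c2ccc(OC)c(OC)c2)ccc1[O-] | intermediate (not isolated)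
16 | 4-[(S)-(3,4-dimethoxyphenyl)(hydroxy)methyl]-3-(4-hydroxy-3-methoxybenzyl)-2-oxotetrahydrofuran-3-carboxylic acid, C8' R, C8 epimers | COc1cc(CC2(C(=O)O)C(=O)OC[C@@H]2[C@H](O)c2ccc(OC)c(OC)c2)ccc1O | intermediate
17 | tris(tert-butyldimethylsilyl) derivative of 16 (silyl ester, C7' silyl ether, aryl silyl ether) | COc1cc(CC2(C(=O)O[Si](C)(C)C(C)(C)C)C(=O)OC[C@@H]2[C@H](O[Si](C)(C)C(C)(C)C)c2ccc(OC)c(OC)c2)ccc1O[Si](C)(C)C(C)(C)C | intermediate (not isolated)
18 | bis(tert-butyldimethylsilyl) ether of 16 with free carboxyl, C8 epimers | COc1cc(CC2(C(=O)O)C(=O)OC[C@@H]2[C@H](O[Si](C)(C)C(C)(C)C)c2ccc(OC)c(OC)c2)ccc1O[Si](C)(C)C(C)(C)C | intermediate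
19 | bis(tert-butyldimethylsilyl) ether of the target lactone, C8 epimers | COc1cc(CC2C(=O)OC[C@@H]2[C@H](O[Si](C)(C)C(C)(C)C)c2ccc(OC)c(OC)c2)ccc1O[Si](C)(C)C(C)(C)C | intermediate (not isolated)
20 | bis(tert-butyldimethylsilyl) ether of the target, 8,8'-trans | COc1cc(C[C@H]2C(=O)OC[C@@H]2[C@H](O[Si](C)(C)C(C)(C)C)c2ccc(OC)c(OC)c2)ccc1O[Si](C)(C)C(C)(C)C | intermediate
21 | (3R,4R)-4-[(S)-(3,4-dimethoxyphenyl)(hydroxy)methyl]-3-(4-hydroxy-3-methoxybenzyl)dihydrofuran-2(3H)-one | COc1cc(C[C@H]2C(=O)OC[C@@H]2[C@H](O)c2ccc(OC)c(OC)c2)ccc1O | target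

Total step count: 14. Longest linear sequence: 11 steps (steps 1–4 and 8–14).

Steps most likely to fail

1. Step 10. What may go wrong: oxidation running on past the lactone, carbon–carbon cyclisation of the C7' cation onto the guaiacyl ring, or anodic loss of CO2 from the relay carboxyl. The fallback is a two-stage oxygenation with known chemistry. It sets out from 12: DDQ in wet CH2Cl2 oxidises the veratrylic CH2 to the aryl ketone, giving the 7'-oxo benzyl ester F1 (base is avoided so that C8' is not enolised). A reagent-controlled Corey–Bakshi–Shibata reduction (Me-CBS of the appropriate hand, BH3·SMe2, THF, −20 °C) should then give the 7'S carbinol, the hydroxy benzyl ester F2. Its hydroxyl, cis to the benzyl ester, closes ring B by transesterification (PPTS, toluene, 60 °C), and the route is rejoined at 14.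

2. Step 11. What may go wrong: lactonisation onto the benzylic hydroxyl, further closure back to the dilactone, or ionisation at C7' while the mixture is acidic. The fallback fixes the regiochemistry by protecting groups and avoids acidification. It sets out from 14: the salt 15 is made as before, dried and persilylated (t-BuMe2SiCl, imidazole, DMF) to the pentasilyl compound F3. Aqueous AcOH in THF cleaves only the two silyl esters and gives the tris-silyl malonic acid F4. Heating in pyridine removes one carboxyl and gives the tris-silyl monoacid F5 (C8 epimers). HF·pyridine at 0 °C frees only the primary hydroxyl to give the hydroxy acid F6, which lactonises onto O9'. The route is rejoined at 19, from which the equilibration of step 13 and step 14 follow.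

3. Step 13. What may go wrong: slow loss of CO2 at the quaternary centre, with desilylation on prolonged heating. The fallback is a radical decarboxylation at room temperature. It sets out from 18: N-hydroxypyridine-2-thione, DCC and catalytic DMAP in CH2Cl2 (dark) give the Barton ester F7. Irradiation with visible light in the presence of t-BuSH replaces the acyloxy group by hydrogen, and the route is rejoined at 19, which is equilibrated with DBU as in step 13.

Further compounds

F1 | step 10 | benzyl 4-(3,4-dimethoxybenzoyl)-3-[3-methoxy-4-(pivaloyloxy)benzyl]-2-oxotetrahydrofuran-3-carboxylate (7'-oxo benzyl ester, configuration as in 12) | COc1cc(C[C@@]2(C(=O)OCc3ccccc3)C(=O)OC[C@@H]2C(=O)c2ccc(OC)c(OC)c2)ccc1OC(=O)C(C)(C)C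
F2 | step 10 | benzyl 4-[(S)-(3,4-dimethoxyphenyl)(hydroxy)methyl]-3-[3-methoxy-4-(pivaloyloxy)benzyl]-2-oxotetrahydrofuran-3-carboxylate (hydroxy benzyl ester) | COc1cc(C[C@@]2(C(=O)OCc3ccccc3)C(=O)OC[C@@H]2[C@H](O)c2ccc(OC)c(OC)c2)ccc1OC(=O)C(C)(C)C
F3 | step 11 | pentakis(tert-butyldimethylsilyl) derivative of the seco diacid (two silyl esters, O9', O7' and aryl silyl ethers) | COc1cc(CC(C(=O)O[Si](C)(C)C(C)(C)C)(C(=O)O[Si](C)(C)C(C)(C)C)[C@H](CO[Si](C)(C)C(C)(C)C)[C@H](O[Si](C)(C)C(C)(C)C)c2ccc(OC)c(OC)c2)ccc1O[Si](C)(C)C(C)(C)C
F4 | step 11 | tris-silyl malonic acid (O9', O7' and aryl silyl ethers, two free carboxyls) | COc1cc(CC(C(=O)O)(C(=O)O)[C@H](CO[Si](C)(C)C(C)(C)C)[C@H](O[Si](C)(C)C(C)(C)C)c2ccc(OC)c(OC)c2)ccc1O[Si](C)(C)C(C)(C)C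
F5 | step 11 | tris-silyl monoacid, C8 epimers | COc1cc(CC(C(=O)O)[C@H](CO[Si](C)(C)C(C)(C)C)[C@H](O[Si](C)(C)C(C)(C)C)c2ccc(OC)c(OC)c2)ccc1O[Si](C)(C)C(C)(C)C
F6 | step 11 | hydroxy acid with free primary hydroxyl (O7' and aryl silyl ethers kept), C8 epimers | COc1cc(CC(C(=O)O)[C@H](CO)[C@H](O[Si](C)(C)C(C)(C)C)c2ccc(OC)c(OC)c2)ccc1O[Si](C)(C)C(C)(C)C
F7 | step 13 | Barton ester (2-thioxopyridin-1(2H)-yl ester) of 18, C8 epimers | COc1cc(CC2(C(=O)ON3C=CC=CC3=S)C(=O)OC[C@@H]2[C@H](O[Si](C)(C)C(C)(C)C)c2ccc(OC)c(OC)c2)ccc1O[Si](C)(C)C(C)(C)C
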